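**Strategy.** The carbocycle is disconnected at C1=C2 and C1–C7. The enoate C7–C1(=C2)–C6H2 of the cyclohexene is read as the aldol-condensation product of a 1,7-dialdehyde whose C7 aldehyde comes from a terminal alkene, CO and H2. The C3/C4/C5 stereotriad (3,4-cis, 4,5-trans) is superimposable on C2–C4 of D-mannose. The precursor is therefore an open-chain 2,3,4-tri-O-galloyl-D-lyxo-hex-5-enal, released by zinc fragmentation of a 6-iodo-mannoside that already carries the three silyl-protected gallates. One flask (hydroformylation, then amine-salt aldol condensation) adds C7 and closes the six-membered ring with the alkene position fixed by connectivity. Oxidation of C7 and desilylation complete the synthesis.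

Key step: step 5

Remark: the natural (3R,4S,5R) configuration encoded by the SMILES is assumed. Ring atoms are numbered as in shikimic acid (C7 = carboxyl carbon), TBS = tert-butyldimethylsilyl, and "G" = 3,4,5-tris(tert-butyldimethylsilyloxy)benzoyl.

**Step 1**
Reactants: 1 gallic acid
Product: 3 3,4,5-tris(tert-butyldimethylsilyloxy)benzoic acid, via tetrasilyl gallate 2 (not isolated)
Conditions: TBSCl (4.5 equiv), imidazole, DMF, rt; then AcOH/THF/H2O (3:1:1), rt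
Reagents that add atoms: tert-butyldimethylsilyl chloride, CC(C)(C)[Si](C)(C)Cl
Why: Exhaustive silylation followed by selective hydrolysis of the much more labile silyl ester (aryl silyl ethers survive dilute acetic acid) is a standard protection of a hydroxybenzoic acid; no stereocentre is involved.

**Step 2**
Reactants: 4 methyl α-D-mannopyranoside
Product: 5 methyl 6-deoxy-6-iodo-α-D-mannopyranoside
Conditions: I2, PPh3, imidazole, THF, reflux
Reagents that add atoms: iodine, II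
Why: Garegg–Samuelsson (Appel-type) iodination should be selective for the only primary hydroxyl of the unprotected pyranoside (SN2 at C6), leaving the stereocentres C1–C5 untouched.

**Step 3**
Reactants: 5 methyl 6-deoxy-6-iodo-α-D-mannopyranoside; 3 3,4,5-tris(tert-butyldimethylsilyloxy)benzoic acid (three equivalents)
Product: 6 methyl 6-deoxy-6-iodo-2,3,4-tri-O-G-α-D-mannopyranoside
Conditions: 3 (3.6 equiv in total), DIC (4 equiv), DMAP (0.6 equiv), CH2Cl2, 0 °C to rt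
Reagents that add atoms: 3,4,5-tris(tert-butyldimethylsilyloxy)benzoic acid (second equivalent of 3), O=C(O)c1cc(O[Si](C)(C)C(C)(C)C)c(O[Si](C)(C)C(C)(C)C)c(O[Si](C)(C)C(C)(C)C)c1; 3,4,5-tris(tert-butyldimethylsilyloxy)benzoic acid (third equivalent of 3), O=C(O)c1cc(O[Si](C)(C)C(C)(C)C)c(O[Si](C)(C)C(C)(C)C)c(O[Si](C)(C)C(C)(C)C)c1
Why: Threefold Steglich esterification consumes one molecule of 3 at each of O-2, O-3 and O-4 of 5, so three molecules of 3 end up in 6, and it forms the O–acyl bonds with retention at C2, C3 and C4, as in routine per-galloylation of glycoside polyols.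

**Step 4**
Reactants: 6 methyl 6-deoxy-6-iodo-2,3,4-tri-O-G-α-D-mannopyranoside
Product: 7 5,6-dideoxy-2,3,4-tri-O-G-D-lyxo-hex-5-enose (open-chain aldehyde)
Conditions: activated Zn dust, THF/H2O (9:1), sonication, 40 °C
Reagents that add atoms: none
Why: Bernet–Vasella reductive fragmentation: zinc insertion into C6–I and elimination across C5–O5 should open the pyranoside to the terminal alkene and a hemiacetal anion that expels methoxide to give the aldehyde, while C2–C4 are not involved and keep the D-manno (= D-lyxo) configuration.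

**Step 5**
Reactants: 7 5,6-dideoxy-2,3,4-tri-O-G-D-lyxo-hex-5-enose
Product: 10 (3R,4S,5R)-3,4,5-tris(G-oxy)cyclohex-1-ene-1-carbaldehyde, via heptanedial 8 (not isolated), via aldol 9 (not isolated)
Conditions: Rh(acac)(CO)2 (2 mol%), BiPhePhos (4 mol%), CO/H2 (1:1, 10 bar), toluene, 60 °C; vent; then Bn2NH·CF3CO2H (0.3 equiv), 25–40 °C
Reagents that add atoms: carbon monoxide, [C-]#[O+]
Why: The rhodium hydride should add anti-Markovnikov to the terminal alkene of 7 (the wide-bite-angle bisphosphite enforces the linear alkyl, which has no β-gallate to eliminate), and CO insertion and hydrogenolysis deliver C7 as the CH2CH2CHO terminus of 8; the ammonium salt then forms the enamine of this unbranched aldehyde, whose α-carbon (C1) attacks the more electrophilic α-acyloxy aldehyde carbon (C2) to give 9, and E1cB loss of water through the iminium gives the conjugated enal 10. The closest known reaction types are tandem hydroformylation–aldol sequences and the dibenzylammonium trifluoroacetate condensation of heptanedials, including sugar-derived ones, to cyclohex-1-enecarbaldehydes. The cyclohexene closes in a 6-(enolexo)-exo-trig mode. No stereocentre of 10 is created here: the two transient centres of 9 (C1, C2) are erased on dehydration, so all diastereomers of 9 converge on 10, while C3, C4 and C5 are carried unchanged from C2, C3 and C4 of D-mannose. The step needs linear rather than branched hydroformylation, enamine formation at the C7 aldehyde rather than at the α-branched α-acyloxy C2 aldehyde, and ring closure faster than β-elimination of the C4 gallate or epimerisation at C3; these are secured by BiPhePhos, by the steric and A(1,3) penalty of the trisubstituted enamine, and by intramolecularity together with a buffered salt that contains no free base. The enoate regiochemistry is fixed by connectivity, because C1 is the only carbon that carries C7 and can reach the C2 aldehyde.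

**Step 6**
Reactants: 10 (3R,4S,5R)-3,4,5-tris(G-oxy)cyclohex-1-ene-1-carbaldehyde
Product: 11 (3R,4S,5R)-3,4,5-tris(G-oxy)cyclohex-1-ene-1-carboxylic acid
Conditions: NaClO2, NaH2PO4, 2-methyl-2-butene, t-BuOH/THF/H2O, 0 °C to rt
Reagents that add atoms: sodium chlorite, [Na+].[O-]Cl=O
Why: Pinnick (Lindgren) oxidation should convert the enal into the enoic acid without touching the alkene, the esters or the aryl silyl ethers, the alkene scavenger consuming the hypochlorous acid formed.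

**Step 7**
Reactants: 11 (3R,4S,5R)-3,4,5-tris(G-oxy)cyclohex-1-ene-1-carboxylic acid
Product: 12 3,4,5-tri-O-galloylshikimic acid
Conditions: HF·pyridine (excess), THF/pyridine, 0 °C to rt
Reagents that add atoms: none
Why: Fluoride-driven cleavage of the nine aryl Si–O bonds under weakly acidic conditions should spare the three aryl esters, the enoic acid and the C1=C2 alkene, which hydrogenolytic deprotection would put at risk.

**Compound list**

1 | gallic acid | O=C(O)c1cc(O)c(O)c(O)c1 | starting material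
2 | tert-butyldimethylsilyl 3,4,5-tris(tert-butyldimethylsilyloxy)benzoate | CC(C)(C)[Si](C)(C)OC(=O)c1cc(O[Si](C)(C)C(C)(C)C)c(O[Si](C)(C)C(C)(C)C)c(O[Si](C)(C)C(C)(C)C)c1 | intermediate
3 | 3,4,5-tris(tert-butyldimethylsilyloxy)benzoic acid | O=C(O)c1cc(O[Si](C)(C)C(C)(C)C)c(O[Si](C)(C)C(C)(C)C)c(O[Si](C)(C)C(C)(C)C)c1 | intermediate
4 | methyl α-D-mannopyranoside | CO[C@H]1O[C@H](CO)[C@@H](O)[C@H](O)[C@@H]1O | starting material
5 | methyl 6-deoxy-6-iodo-α-D-mannopyranoside | CO[C@H]1O[C@H](CI)[C@@H](O)[C@H](O)[C@@H]1O | intermediate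
6 | methyl 6-deoxy-6-iodo-2,3,4-tris-O-[3,4,5-tris(tert-butyldimethylsilyloxy)benzoyl]-α-D-mannopyranoside | CO[C@H]1O[C@H](CI)[C@@H](OC(=O)c2cc(O[Si](C)(C)C(C)(C)C)c(O[Si](C)(C)C(C)(C)C)c(O[Si](C)(C)C(C)(C)C)c2)[C@H](OC(=O)c2cc(O[Si](C)(C)C(C)(C)C)c(O[Si](C)(C)C(C)(C)C)c(O[Si](C)(C)C(C)(C)C)c2)[C@@H]1OC(=O)c2cc(O[Si](C)(C)C(C)(C)C)c(O[Si](C)(C)C(C)(C)C)c(O[Si](C)(C)C(C)(C)C)c2 | intermediate
7 | 5,6-dideoxy-2,3,4-tris-O-[3,4,5-tris(tert-butyldimethylsilyloxy)benzoyl]-D-lyxo-hex-5-enose (open-chain aldehyde) | O=C[C@@H](OC(=O)c1cc(O[Si](C)(C)C(C)(C)C)c(O[Si](C)(C)C(C)(C)C)c(O[Si](C)(C)C(C)(C)C)c1)[C@@H](OC(=O)c1cc(O[Si](C)(C)C(C)(C)C)c(O[Si](C)(C)C(C)(C)C)c(O[Si](C)(C)C(C)(C)C)c1)[C@H](OC(=O)c1cc(O[Si](C)(C)C(C)(C)C)c(O[Si](C)(C)C(C)(C)C)c(O[Si](C)(C)C(C)(C)C)c1)C=C | intermediate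
8 | 5,6-dideoxy-2,3,4-tris-O-[3,4,5-tris(tert-butyldimethylsilyloxy)benzoyl]-D-lyxo-heptodialdose (heptanedial) | O=C[C@@H](OC(=O)c1cc(O[Si](C)(C)C(C)(C)C)c(O[Si](C)(C)C(C)(C)C)c(O[Si](C)(C)C(C)(C)C)c1)[C@@H](OC(=O)c1cc(O[Si](C)(C)C(C)(C)C)c(O[Si](C)(C)C(C)(C)C)c(O[Si](C)(C)C(C)(C)C)c1)[C@H](OC(=O)c1cc(O[Si](C)(C)C(C)(C)C)c(O[Si](C)(C)C(C)(C)C)c(O[Si](C)(C)C(C)(C)C)c1)CCC=O | intermediate
9 | 2-hydroxy-3,4,5-tris[3,4,5-tris(tert-butyldimethylsilyloxy)benzoyloxy]cyclohexane-1-carbaldehyde (acyloxy carbons configured as in 8; C1/C2 diastereomer mixture) | O=CC1C[C@@H](OC(=O)c2cc(O[Si](C)(C)C(C)(C)C)c(O[Si](C)(C)C(C)(C)C)c(O[Si](C)(C)C(C)(C)C)c2)[C@H](OC(=O)c2cc(O[Si](C)(C)C(C)(C)C)c(O[Si](C)(C)C(C)(C)C)c(O[Si](C)(C)C(C)(C)C)c2)[C@H](OC(=O)c2cc(O[Si](C)(C)C(C)(C)C)c(O[Si](C)(C)C(C)(C)C)c(O[Si](C)(C)C(C)(C)C)c2)C1O | intermediate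
10 | (3R,4S,5R)-3,4,5-tris[3,4,5-tris(tert-butyldimethylsilyloxy)benzoyloxy]cyclohex-1-ene-1-carbaldehyde | O=CC1=C[C@@H](OC(=O)c2cc(O[Si](C)(C)C(C)(C)C)c(O[Si](C)(C)C(C)(C)C)c(O[Si](C)(C)C(C)(C)C)c2)[C@@H](OC(=O)c2cc(O[Si](C)(C)C(C)(C)C)c(O[Si](C)(C)C(C)(C)C)c(O[Si](C)(C)C(C)(C)C)c2)[C@H](OC(=O)c2cc(O[Si](C)(C)C(C)(C)C)c(O[Si](C)(C)C(C)(C)C)c(O[Si](C)(C)C(C)(C)C)c2)C1 | intermediate
11 | (3R,4S,5R)-3,4,5-tris[3,4,5-tris(tert-butyldimethylsilyloxy)benzoyloxy]cyclohex-1-ene-1-carboxylic acid | O=C(O)C1=C[C@@H](OC(=O)c2cc(O[Si](C)(C)C(C)(C)C)c(O[Si](C)(C)C(C)(C)C)c(O[Si](C)(C)C(C)(C)C)c2)[C@@H](OC(=O)c2cc(O[Si](C)(C)C(C)(C)C)c(O[Si](C)(C)C(C)(C)C)c(O[Si](C)(C)C(C)(C)C)c2)[C@H](OC(=O)c2cc(O[Si](C)(C)C(C)(C)C)c(O[Si](C)(C)C(C)(C)C)c(O[Si](C)(C)C(C)(C)C)c2)C1 | intermediate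
12 | 3,4,5-tri-O-galloylshikimic acid | O=C(O)C1=C[C@@H](OC(=O)c2cc(O)c(O)c(O)c2)[C@@H](OC(=O)c2cc(O)c(O)c(O)c2)[C@H](OC(=O)c2cc(O)c(O)c(O)c2)C1 | target

**Step count and risks**

Total step count: 7. Longest linear sequence: 6 steps (steps 2–7 from methyl α-D-mannopyranoside; equally steps 1 and 3–7 from gallic acid).

Steps most likely to fail:

1. **Step 5.** The α-acyloxy aldehyde may form its own enamine or enol and lose the C4 gallate by β-elimination, or epimerise at C3, before the ring closes; branched hydroformylation would also expel the allylic gallate. The fallback sets out from 7 and comes back at 11, closing the same C1–C2 bond without amine catalysis and with C7 brought in at the acid oxidation level. Cross-metathesis of 7 with tert-butyl acrylate (Hoveyda–Grubbs II, CH2Cl2, 40 °C) should give the (E)-enoate aldehyde F1. Copper hydride conjugate reduction with intramolecular aldol addition (Stryker's reagent, toluene, −40 to 0 °C) should give the cyclic β-hydroxy ester F2. MsCl/Et3N should give the mesylate F3, which eliminates in the same flask (E1cB, towards the ester only) to the tert-butyl enoate F4. TFA/CH2Cl2 then cleaves the tert-butyl ester to 11, so step 6 is bypassed as well.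

2. **Step 4.** Simple reductive deiodination may compete with ring opening on the heavily esterified substrate, and the freshly unmasked tri-acyloxy aldehyde may lose or shift a gallate in the presence of zinc salts and water. The fallback sets out from 5 and comes back at 7; the fragmentation is done on the robust free triol and the aldehyde is unveiled last under non-reducing conditions. Zinc fragmentation of 5 (Zn, THF/H2O) should give the lactol 5,6-dideoxy-D-lyxo-hex-5-enofuranose F5. EtSH/conc. HCl at 0 °C opens it to the diethyl dithioacetal triol F6. Threefold Steglich esterification with 3 (3.6 equiv, DIC, DMAP) should give the tri-ester dithioacetal F7, now on unhindered open-chain hydroxyls. PhI(OCOCF3)2 in aqueous MeCN at 0 °C then releases 7.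

3. **Step 3.** Exhaustive acylation may stall at the bis-ester stage, and during the long DMAP-mediated reaction the primary iodide may be displaced by carboxylate, by DMAP or by O-3 (3,6-anhydro ring). The fallback sets out from 4 and comes back at 6, esterifying before the iodide exists. Tritylation of 4 (TrCl, pyridine, DMAP) should give methyl 6-O-trityl-α-D-mannopyranoside F8. Threefold Steglich esterification with 3 (3.6 equiv, DIC, DMAP) gives the trityl tri-ester F9. TFA (2%)/Et3SiH in CH2Cl2 at 0 °C removes the trityl group to give the 6-hydroxy tri-ester F10. Garegg–Samuelsson iodination (I2, PPh3, imidazole, toluene, 70 °C) then gives 6.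

**Further compounds**

F1 | step 5 | tert-butyl (E)-enoate aldehyde from cross-metathesis of 7 (4,5,6-tris-O-acyl-7-oxohept-2-enoate, acyloxy carbons as in 7) | O=C[C@@H](OC(=O)c1cc(O[Si](C)(C)C(C)(C)C)c(O[Si](C)(C)C(C)(C)C)c(O[Si](C)(C)C(C)(C)C)c1)[C@@H](OC(=O)c1cc(O[Si](C)(C)C(C)(C)C)c(O[Si](C)(C)C(C)(C)C)c(O[Si](C)(C)C(C)(C)C)c1)[C@H](OC(=O)c1cc(O[Si](C)(C)C(C)(C)C)c(O[Si](C)(C)C(C)(C)C)c(O[Si](C)(C)C(C)(C)C)c1)/C=C/C(=O)OC(C)(C)C
F2 | step 5 | tert-butyl 2-hydroxy-3,4,5-tris[3,4,5-tris(tert-butyldimethylsilyloxy)benzoyloxy]cyclohexane-1-carboxylate (C1/C2 mixture) | CC(C)(C)OC(=O)C1C[C@@H](OC(=O)c2cc(O[Si](C)(C)C(C)(C)C)c(O[Si](C)(C)C(C)(C)C)c(O[Si](C)(C)C(C)(C)C)c2)[C@H](OC(=O)c2cc(O[Si](C)(C)C(C)(C)C)c(O[Si](C)(C)C(C)(C)C)c(O[Si](C)(C)C(C)(C)C)c2)[C@H](OC(=O)c2cc(O[Si](C)(C)C(C)(C)C)c(O[Si](C)(C)C(C)(C)C)c(O[Si](C)(C)C(C)(C)C)c2)C1O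
F3 | step 5 | mesylate of F2 (C1/C2 mixture) | CC(C)(C)OC(=O)C1C[C@@H](OC(=O)c2cc(O[Si](C)(C)C(C)(C)C)c(O[Si](C)(C)C(C)(C)C)c(O[Si](C)(C)C(C)(C)C)c2)[C@H](OC(=O)c2cc(O[Si](C)(C)C(C)(C)C)c(O[Si](C)(C)C(C)(C)C)c(O[Si](C)(C)C(C)(C)C)c2)[C@H](OC(=O)c2cc(O[Si](C)(C)C(C)(C)C)c(O[Si](C)(C)C(C)(C)C)c(O[Si](C)(C)C(C)(C)C)c2)C1OS(C)(=O)=O
F4 | step 5 | tert-butyl (3R,4S,5R)-3,4,5-tris[3,4,5-tris(tert-butyldimethylsilyloxy)benzoyloxy]cyclohex-1-ene-1-carboxylate | CC(C)(C)OC(=O)C1=C[C@@H](OC(=O)c2cc(O[Si](C)(C)C(C)(C)C)c(O[Si](C)(C)C(C)(C)C)c(O[Si](C)(C)C(C)(C)C)c2)[C@@H](OC(=O)c2cc(O[Si](C)(C)C(C)(C)C)c(O[Si](C)(C)C(C)(C)C)c(O[Si](C)(C)C(C)(C)C)c2)[C@H](OC(=O)c2cc(O[Si](C)(C)C(C)(C)C)c(O[Si](C)(C)C(C)(C)C)c(O[Si](C)(C)C(C)(C)C)c2)C1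
F5 | step 4 | 5,6-dideoxy-D-lyxo-hex-5-enofuranose (anomer mixture) | OC1[C@@H](O)[C@@H](O)[C@@H](C=C)O1
F6 | step 4 | 5,6-dideoxy-D-lyxo-hex-5-enose diethyl dithioacetal | CCSC(SCC)[C@@H](O)[C@@H](O)[C@H](O)C=C
F7 | step 4 | 5,6-dideoxy-2,3,4-tris-O-[3,4,5-tris(tert-butyldimethylsilyloxy)benzoyl]-D-lyxo-hex-5-enose diethyl dithioacetal | CCSC(SCC)[C@@H](OC(=O)c1cc(O[Si](C)(C)C(C)(C)C)c(O[Si](C)(C)C(C)(C)C)c(O[Si](C)(C)C(C)(C)C)c1)[C@@H](OC(=O)c1cc(O[Si](C)(C)C(C)(C)C)c(O[Si](C)(C)C(C)(C)C)c(O[Si](C)(C)C(C)(C)C)c1)[C@H](OC(=O)c1cc(O[Si](C)(C)C(C)(C)C)c(O[Si](C)(C)C(C)(C)C)c(O[Si](C)(C)C(C)(C)C)c1)C=C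
F8 | step 3 | methyl 6-O-trityl-α-D-mannopyranoside | CO[C@H]1O[C@H](COC(c2ccccc2)(c2ccccc2)c2ccccc2)[C@@H](O)[C@H](O)[C@@H]1O
F9 | step 3 | methyl 6-O-trityl-2,3,4-tris-O-[3,4,5-tris(tert-butyldimethylsilyloxy)benzoyl]-α-D-mannopyranoside | CO[C@H]1O[C@H](COC(c2ccccc2)(c2ccccc2)c2ccccc2)[C@@H](OC(=O)c2cc(O[Si](C)(C)C(C)(C)C)c(O[Si](C)(C)C(C)(C)C)c(O[Si](C)(C)C(C)(C)C)c2)[C@H](OC(=O)c2cc(O[Si](C)(C)C(C)(C)C)c(O[Si](C)(C)C(C)(C)C)c(O[Si](C)(C)C(C)(C)C)c2)[C@@H]1OC(=O)c2cc(O[Si](C)(C)C(C)(C)C)c(O[Si](C)(C)C(C)(C)C)c(O[Si](C)(C)C(C)(C)C)c2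
F10 | step 3 | methyl 2,3,4-tris-O-[3,4,5-tris(tert-butyldimethylsilyloxy)benzoyl]-α-D-mannopyranoside | CO[C@H]1O[C@H](CO)[C@@H](OC(=O)c2cc(O[Si](C)(C)C(C)(C)C)c(O[Si](C)(C)C(C)(C)C)c(O[Si](C)(C)C(C)(C)C)c2)[C@H](OC(=O)c2cc(O[Si](C)(C)C(C)(C)C)c(O[Si](C)(C)C(C)(C)C)c(O[Si](C)(C)C(C)(C)C)c2)[C@@H]1OC(=O)c2cc(O[Si](C)(C)C(C)(C)C)c(O[Si](C)(C)C(C)(C)C)c(O[Si](C)(C)C(C)(C)C)c2
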